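Readings and results come from a simulation with constants of no real substance; noise was put on by code.

The zeta run is the very flask asked about, followed to 1.5 min. Beside it I set a neighbour that differs in one charge: 0.50 mM of substrate instead of 0.20 mM, with the same 0.300 mM of coupling partner.

the same everywhere: substrate 0.20 mM

| flask | coupling partner | remark | time |
|---|---|---|---|
| zeta | 0.30 mM | the very flask that is asked about, followed so far |  |
| flask | 0.300 mM |  | 8.0 min |

zeta run (percent of the substrate charged)

| time / s | double product / % | substrate / % |
|---|---|---|
| 25.0 | 4.6 | 57.9 |
| 30.0 | 4.5 | 52.3 |
| 40.0 | 6.9 | 45.1 |
| 60.0 | 7.1 | 33.7 |
| 80.0 | 8.9 | 25.6 |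
| 90.0 | 9.7 | 23.5 |

(scatter of a reading: 0.5 percentage points)

- time up to 8.0 min at which double product stands highest
- the amount of double product, in percent of the substrate charged, at that time

I take it that every substrate that reacts takes one coupling partner, and that each double product has taken a second. At the last reading 1.13 is then the partner demand, coupling partner used per substrate consumed: one for the substrate, plus the share of double product.

I hold this demand against the charged ratio [coupling partner]/[substrate] to find each end state. In the flask that ratio is 1.50, more than the demand, so the substrate can react to its end. At the demand as read, 24.9% of the partner's charge is then over, and I hold that as an upper figure, since any partner taken up later comes out of it. In the neighbour the ratio is 0.600, less than the demand, so coupling partner is the limiting reagent and I reckon that the neighbour stops with 46.8% of its substrate unreacted.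

With partner to spare in the flask, I expect it to turn on double product. My own reckoning therefore puts the peak soon after 1.5 min and under 12.7% of the substrate charged, the share read above.

The forecast differs, with 8 min (range 7 min to 8 min) and 13.5% (range 10.8% to 19.5%): “No decay is seen, so I expect the maximum at the end of the window”.

The flask peaks at 1.68 min with 9.17% of double product.

    substrate + coupling partner → single product (k = 91.0 M⁻¹ s⁻¹)
    coupling partner + single product → double product (k = 53.0 M⁻¹ s⁻¹)
    coupling partner + double product → tris adduct (k = 34.0 M⁻¹ s⁻¹)
    coupling partner + tris adduct → tetra adduct (k = 190 M⁻¹ s⁻¹)
    single product → side product (k = 0.0460 s⁻¹)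

Double product then falls to 5.27% by 8.00 min. At the peak 21.1% of the substrate stands, so the partner demand reckons 40.6% of the partner's charge left, and the flask holds 35.7%. By 8.00 min the flask holds 14% of the partner's charge, under the upper figure of 24.9%. The neighbour, reckoned at 46.8%, holds 46% of its substrate unreacted at 8.00 min.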